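The route rests on cutting the C5–C6 bond, between the ring CH2 next to CHBr and the spiro carbon. This opens the spirocycle to a chain on a 2,6,6-trimethylcyclohexene. The feature exploited is that spiro carbon C6 lies between C7 (CMe2) and C11 (C=CH2) of the enone ring. That pattern is what the tetrasubstituted alkene of β-cyclocitral leaves after attack at its chain-bearing carbon and proton loss from its methyl. In one operation the key step closes ring C1–C6, builds the quaternary spiro centre and releases the exocyclic methylene. Its precursor is the acyclic primary triflate TfOCH2–CHBr–C(Me)Cl–CH2–CH(OAc)–cyclogeranyl. Its three stereocentres come from asymmetric methallylboration and catalytic enantioselective bromochlorination of a lactone-derived Z-allylic alcohol.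

Key step: step 10

Numbering (spiro[5.5]undecane, also used for the future ring atoms of the open-chain compounds): C1 CH(OAc), C2 CH2, C3 C(Me)Cl, C4 CHBr, C5 CH2, C6 spiro, C7 CMe2, C8, C9, C10 (C=O), C11 (C=CH2). The target is 1S,3R,4R,6R.

Assumption: the antipode of the Schiff-base ligand that delivers the 3R,4R bromochloride in step 8 is found by a trial with both antipodes, since both are accessible and the sense of induction is catalyst-controlled.

Step 1
Reactants: 1 methallyl chloride (3-chloro-2-methylprop-1-ene)
Product: 3 B-methallyldiisopinocampheylborane ((+)-α-pinene series; kept in ether solution), via methallylmagnesium chloride 2 (not isolated)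
Conditions: Mg turnings, THF, 0 °C to rt, slow addition; then (−)-Ipc2BOMe, Et2O, −78 °C to rt
Reagents that add atoms: magnesium [Mg] (stays only in 2); (−)-B-methoxydiisopinocampheylborane COB([C@@H]1C[C@@H]2C[C@H]([C@H]1C)C2(C)C)[C@@H]1C[C@@H]2C[C@H]([C@H]1C)C2(C)C
Why: Grignard formation from the allylic chloride followed by B–OMe to B–C exchange (transmetalation) is the standard preparation of allyl-type diisopinocampheylboranes, and the symmetric methallyl unit raises no allylic regiochemistry.

Step 2
Reactants: 3 B-methallyldiisopinocampheylborane; 4 β-cyclocitral (2,6,6-trimethylcyclohex-1-ene-1-carbaldehyde)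
Product: 6 (1S)-3-methyl-1-(2,6,6-trimethylcyclohex-1-en-1-yl)but-3-en-1-ol, via diisopinocampheylborinate ester 5 (not isolated)
Conditions: Et2O, −78 °C to −20 °C; then 3 M NaOH, 30% H2O2, 0 °C to rt
Reagents that add atoms: none
Why: Reagent-controlled asymmetric methallylboration runs through a closed chair (Zimmerman–Traxler) transition state, so only 1,2-addition is open to the hindered enal, and the (+)-α-pinene-derived ligands expose the aldehyde face that gives the S carbinol (future C1) whenever the aldehyde residue outranks the allylic CH2, after which alkaline peroxide cleaves the borinate.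

Step 3
Reactants: 6 (S)-homoallylic alcohol; 7 acryloyl chloride
Product: 8 (1S)-3-methyl-1-(2,6,6-trimethylcyclohex-1-en-1-yl)but-3-en-1-yl acrylate
Conditions: Et3N, DMAP (cat), CH2Cl2, −20 °C to 0 °C
Reagents that add atoms: none
Why: DMAP-catalysed O-acylation with an acid chloride works on hindered secondary alcohols, the amine base and low temperature keep the ionisable allylic carbinol intact, and no bond to the stereocentre is broken.

Step 4
Reactants: 8 acrylate
Product: 9 (6S)-4-methyl-6-(2,6,6-trimethylcyclohex-1-en-1-yl)-5,6-dihydro-2H-pyran-2-one
Conditions: second-generation Ru–NHC benzylidene metathesis catalyst (5 mol %), toluene (0.01 M), 80 °C, argon sparge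
Reagents that add atoms: none
Why: Ring-closing metathesis of an acrylate with a 1,1-disubstituted alkene to a six-membered unsaturated lactone is well established with second-generation catalysts, the tetrasubstituted ring alkene is inert, and the small ring can hold the new trisubstituted alkene only in the Z form needed later.

Step 5
Reactants: 9 dihydropyranone
Product: 10 (2Z,5S)-3-methyl-5-(2,6,6-trimethylcyclohex-1-en-1-yl)pent-2-ene-1,5-diol
Conditions: DIBAL-H (4.5 equiv), CH2Cl2, −78 °C to 0 °C; aq Rochelle salt
Reagents that add atoms: none
Why: Excess DIBAL-H reduces the unsaturated lactone in 1,2-fashion all the way to the diol without conjugate reduction, so the temporary ring opens while the Z geometry and the carbinol centre are kept.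

Step 6
Reactants: 10 Z-enediol
Product: 12 (1S,3Z)-5-(tert-butyldimethylsilyloxy)-3-methyl-1-(2,6,6-trimethylcyclohex-1-en-1-yl)pent-3-en-1-yl acetate, via primary TBS ether 11 (not isolated)
Conditions: TBSCl (1.05 equiv), Et3N, DMAP (cat), CH2Cl2, 0 °C; then Ac2O, Et3N, DMAP, rt
Reagents that add atoms: tert-butyldimethylsilyl chloride CC(C)(C)[Si](C)(C)Cl; acetic anhydride CC(=O)OC(C)=O
Why: Steric differentiation lets the bulky silyl chloride react only at the primary allylic hydroxyl, and DMAP-catalysed acetylation in the same flask then caps the hindered secondary hydroxyl with retention because only O–H bonds are involved.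

Step 7
Reactants: 12 silyl ether acetate
Product: 13 (1S,3Z)-5-hydroxy-3-methyl-1-(2,6,6-trimethylcyclohex-1-en-1-yl)pent-3-en-1-yl acetate
Conditions: HF·pyridine, excess pyridine, THF, 0 °C
Reagents that add atoms: none
Why: Fluoride-driven desilylation in a pyridine-buffered medium frees the primary allylic alcohol without acetate migration, hydrolysis or ionisation of the allylic acetate.

Step 8
Reactants: 13 Z-allylic alcohol
Product: 14 (1S,3R,4R)-4-bromo-3-chloro-5-hydroxy-3-methyl-1-(2,6,6-trimethylcyclohex-1-en-1-yl)pentyl acetate
Conditions: NBS (1.1 equiv), ClTi(OiPr)3 (1.1 equiv), chiral tridentate O,N,O Schiff-base ligand (20 mol %), hexanes, −20 °C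
Reagents that add atoms: N-bromosuccinimide O=C1CCC(=O)N1Br; chlorotitanium triisopropoxide CC(C)O[Ti](Cl)(OC(C)C)OC(C)C
Why: In this titanium-templated catalytic enantioselective bromochlorination the allylic alkoxide binds to the chiral titanium complex, bromine is delivered to one face of the bound alkene and chloride opens the bromonium anti at the tertiary carbon, so the Z geometry becomes the 3R,4R pair under catalyst control with Br next to CH2OH, the unbound, hindered and acetoxy-deactivated ring alkene is bypassed, and any minor enantiomer carried from step 2 becomes a separable diastereomer.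

Step 9
Reactants: 14 bromochloro alcohol
Product: 15 (2R,3R,5S)-5-acetoxy-2-bromo-3-chloro-3-methyl-5-(2,6,6-trimethylcyclohex-1-en-1-yl)pentyl trifluoromethanesulfonate
Conditions: Tf2O (1.15 equiv), 2,6-di-tert-butyl-4-methylpyridine (DTBMP, 1.5 equiv), CH2Cl2, −78 °C; cold pentane, short cold silica pad; used at once
Reagents that add atoms: trifluoromethanesulfonic anhydride O=S(=O)(OS(=O)(=O)C(F)(F)F)C(F)(F)F
Why: O-sulfonylation of a primary alcohol with triflic anhydride and a non-nucleophilic pyridine is fast at −78 °C, touches no bond at a stereocentre, and the inductive pull of the β-bromine should make the primary triflate stable enough for a rapid cold work-up.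

Step 10
Reactants: 15 primary triflate
Product: 16 (1S,3R,4R,6R)-4-bromo-3-chloro-3,7,7-trimethyl-11-methylidenespiro[5.5]undecan-1-yl acetate
Conditions: DTBMP (2 equiv), CH2Cl2–(CF3)2CHOH 4:1 (0.01 M), −40 °C to 0 °C; aq NaHCO3
Reagents that add atoms: none
Why: Proposed new method: in the ionising but non-nucleophilic medium the C5–OTf bond is displaced from the rear by the π bond of the tetrasubstituted ring alkene, with the neighbouring bromine lending at most weak bridging, so C5 bonds to the chain-bearing alkene carbon C6, the charge lands on the methyl-bearing carbon C11 as a tertiary cation, and the hindered pyridine removes a methyl proton to leave the exocyclic methylene. The closest known reaction types are the π-assisted solvolysis of alkenyl sulfonates, the bromine-assisted solvolysis of vicinal bromo halides in fluorinated alcohols with alkene capture, and cation–olefin closures onto cyclogeranyl alkenes, whereas a β-bromo primary triflate as the electrophile for a spiro quaternary carbon beside CMe2 has not been shown. The one ring closed is the halogenated cyclohexane C1–C6, by a 6-exo-tet displacement at C5 that is also 6-exo with respect to the alkene and should be preferred over the 7-endo alternative at C11. The only new stereocentre, C6, is controlled by a chair transition state relayed from C1, C3 and C4: OAc, Cl and Br sit equatorial, the C3 methyl is axial, and the flat cationic C11 rather than the bulky CMe2 takes the axial site facing the axial hydrogens of C2 and C4, which gives 6R, while C4 keeps its configuration because its C–Br bond is never broken and C5 is not stereogenic. The step needs chemoselective ionisation, site selectivity and regioselective proton loss: the triflate is by far the best leaving group and should depart at or below 0 °C, where the tertiary chloride and the allylic acetate stay bound, attack at C4 of any bridged ion is blocked by the adjacent C(Me)Cl carbon, and the bulky base reaches the methyl more easily than the ring CH2.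

Step 11
Reactants: 16 spirocyclic exo-methylene compound
Product: 17 (1S,3R,4R,6R)-4-bromo-3-chloro-10-hydroxy-3,7,7-trimethyl-11-methylidenespiro[5.5]undecan-1-yl acetate (C10 configuration left open)
Conditions: SeO2 (cat, 0.3 equiv), t-BuOOH (3 equiv, decane solution), CH2Cl2, 0 °C to rt
Reagents that add atoms: selenium dioxide O=[Se]=O; tert-butyl hydroperoxide CC(C)(C)OO
Why: Riley-type allylic oxidation (ene reaction at the terminal methylene carbon, then [2,3]-sigmatropic shift) restores the exocyclic alkene and puts the hydroxyl on C10, the only allylic C–H position because the other neighbour of C11 is the quaternary C6, and the configuration of the new carbinol is irrelevant since it is oxidised next.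

Step 12
Reactants: 17 allylic alcohol
Product: 18 (1S,3R,4R,6R)-4-bromo-3-chloro-3,7,7-trimethyl-11-methylidene-10-oxospiro[5.5]undecan-1-yl acetate
Conditions: Dess–Martin periodinane (1.3 equiv), CH2Cl2, 0 °C to rt
Reagents that add atoms: none
Why: Dess–Martin oxidation converts the secondary allylic alcohol into the ketone under mild conditions that leave both halides, the acetate and the sensitive α-methylene ketone untouched.

Step 13
Reactants: 18 α-methylene ketone
Product: 19 (1S,3R,4R,6R)-4-bromo-3-chloro-3,7,7-trimethyl-11-methylidene-10-(trimethylsilyloxy)spiro[5.5]undec-9-en-1-yl acetate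
Conditions: TMSOTf (1.5 equiv), i-Pr2NEt (3 equiv), CH2Cl2, −78 °C to 0 °C; cold aq NaHCO3
Reagents that add atoms: trimethylsilyl trifluoromethanesulfonate C[Si](C)(C)OS(=O)(=O)C(F)(F)F
Why: Soft enolisation (silyl triflate activation of the carbonyl plus a hindered amine) can take a proton only from C9 because C11 carries none, avoids the strong bases that would cause loss of HBr, HCl or acetate, and the non-nucleophilic amine spares the Michael acceptor.

Step 14
Reactants: 19 silyl dienol ether
Product: 20 (1S,3R,4R,6R)-4-bromo-3-chloro-3,7,7-trimethyl-11-methylidene-10-oxospiro[5.5]undec-8-en-1-yl acetate (target CNP0161807.1)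
Conditions: Pd(OAc)2 (1.1 equiv), MeCN, rt
Reagents that add atoms: none
Why: In the Saegusa–Ito oxidation Pd(II) attacks the silyl enol ether to give an oxo-π-allyl palladium species that undergoes β-hydride elimination from C8, which installs the C8=C9 alkene and hence the cross-conjugated dienone without touching any stereocentre.

Compound list
1 | methallyl chloride (3-chloro-2-methylprop-1-ene) | C=C(C)CCl | starting material
2 | methallylmagnesium chloride | C=C(C)C[Mg]Cl | intermediate
3 | B-methallyldiisopinocampheylborane, (+)-α-pinene series | C=C(C)CB([C@@H]1C[C@@H]2C[C@H]([C@H]1C)C2(C)C)[C@@H]1C[C@@H]2C[C@H]([C@H]1C)C2(C)C | intermediate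
4 | β-cyclocitral | CC1=C(C=O)C(C)(C)CCC1 | starting material
5 | diisopinocampheylborinate ester of 6 | CC1=C([C@@H](OB([C@@H]2C[C@@H]3C[C@H]([C@H]2C)C3(C)C)[C@@H]2C[C@@H]3C[C@H]([C@H]2C)C3(C)C)CC(C)=C)C(C)(C)CCC1 | intermediate
6 | (1S)-3-methyl-1-(2,6,6-trimethylcyclohex-1-en-1-yl)but-3-en-1-ol | CC1=C([C@@H](O)CC(C)=C)C(C)(C)CCC1 | intermediate
7 | acryloyl chloride | C=CC(=O)Cl | starting material
8 | (1S)-3-methyl-1-(2,6,6-trimethylcyclohex-1-en-1-yl)but-3-en-1-yl acrylate | CC1=C([C@@H](OC(=O)C=C)CC(C)=C)C(C)(C)CCC1 | intermediate
9 | (6S)-4-methyl-6-(2,6,6-trimethylcyclohex-1-en-1-yl)-5,6-dihydro-2H-pyran-2-one | CC1=C([C@@H]2CC(C)=CC(=O)O2)C(C)(C)CCC1 | intermediate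
10 | (2Z,5S)-3-methyl-5-(2,6,6-trimethylcyclohex-1-en-1-yl)pent-2-ene-1,5-diol | CC1=C([C@@H](O)C/C(C)=C\CO)C(C)(C)CCC1 | intermediate
11 | (1S,3Z)-5-(tert-butyldimethylsilyloxy)-3-methyl-1-(2,6,6-trimethylcyclohex-1-en-1-yl)pent-3-en-1-ol | CC1=C([C@@H](O)C/C(C)=C\CO[Si](C)(C)C(C)(C)C)C(C)(C)CCC1 | intermediate
12 | (1S,3Z)-5-(tert-butyldimethylsilyloxy)-3-methyl-1-(2,6,6-trimethylcyclohex-1-en-1-yl)pent-3-en-1-yl acetate | CC1=C([C@@H](OC(C)=O)C/C(C)=C\CO[Si](C)(C)C(C)(C)C)C(C)(C)CCC1 | intermediate
13 | (1S,3Z)-5-hydroxy-3-methyl-1-(2,6,6-trimethylcyclohex-1-en-1-yl)pent-3-en-1-yl acetate | CC1=C([C@@H](OC(C)=O)C/C(C)=C\CO)C(C)(C)CCC1 | intermediate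
14 | (1S,3R,4R)-4-bromo-3-chloro-5-hydroxy-3-methyl-1-(2,6,6-trimethylcyclohex-1-en-1-yl)pentyl acetate | CC1=C([C@@H](OC(C)=O)C[C@@](C)(Cl)[C@H](Br)CO)C(C)(C)CCC1 | intermediate
15 | (2R,3R,5S)-5-acetoxy-2-bromo-3-chloro-3-methyl-5-(2,6,6-trimethylcyclohex-1-en-1-yl)pentyl triflate | CC1=C([C@@H](OC(C)=O)C[C@@](C)(Cl)[C@H](Br)COS(=O)(=O)C(F)(F)F)C(C)(C)CCC1 | intermediate
16 | (1S,3R,4R,6R)-4-bromo-3-chloro-3,7,7-trimethyl-11-methylidenespiro[5.5]undecan-1-yl acetate | C=C1CCCC(C)(C)[C@]12C[C@@H](Br)[C@](C)(Cl)C[C@@H]2OC(C)=O | intermediate
17 | 10-hydroxy derivative of 16 (C10 epimers, centre removed in step 12) | C=C1C(O)CCC(C)(C)[C@]12C[C@@H](Br)[C@](C)(Cl)C[C@@H]2OC(C)=O | intermediate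
18 | (1S,3R,4R,6R)-4-bromo-3-chloro-3,7,7-trimethyl-11-methylidene-10-oxospiro[5.5]undecan-1-yl acetate | C=C1C(=O)CCC(C)(C)[C@]12C[C@@H](Br)[C@](C)(Cl)C[C@@H]2OC(C)=O | intermediate
19 | 10-trimethylsilyloxy-9-ene (silyl dienol ether of 18) | C=C1C(O[Si](C)(C)C)=CCC(C)(C)[C@]12C[C@@H](Br)[C@](C)(Cl)C[C@@H]2OC(C)=O | intermediate
20 | (1S,3R,4R,6R)-4-bromo-3-chloro-3,7,7-trimethyl-11-methylidene-10-oxospiro[5.5]undec-8-en-1-yl acetate | C=C1C(=O)C=CC(C)(C)[C@]12C[C@@H](Br)[C@](C)(Cl)C[C@@H]2OC(C)=O | target

Total step count: 14.
Longest linear sequence: 14 steps from methallyl chloride 1 (13 from β-cyclocitral 4).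

Steps most likely to fail

1. Step 10.
- **What may go wrong:**
  - The π-displacement may be too slow, so the tertiary chloride or the allylic acetate ionises first.
  - Bonding may occur at the methyl-bearing alkene carbon, giving a seven-membered closure.
  - A bridged bromonium may be opened at the secondary carbon, giving a five-membered closure.
  - Facial selectivity at the ring alkene may be poor.
  - The proton may be lost toward the ring CH2.
  - The acetate carbonyl may intercept the tertiary cation.
- **Fallback (known chemistry, from 13 back to 16):** the halogens are postponed. Diethyl chlorophosphate and pyridine convert the primary alcohol of 13 into the Z-allylic diethyl phosphate F1. Ionisation with Et2AlCl in CH2Cl2 at −78 °C triggers a neryl-type allyl cation–olefin cyclisation. The Z geometry lets the allylic terminus reach the same ring alkene carbon, which should give the spiro diene acetate F2, with the C3=C4 alkene in the new ring and the exocyclic methylene at C11. Electrophilic bromochlorination of the more electron-rich trisubstituted alkene with tetrabutylammonium dichlorobromate follows. Bromine should be taken up on the face away from the axial C11, and chloride should enter anti at the tertiary C3. This should lead to 16 after separation of diastereomers.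

2. Step 8.
- **What may go wrong:** a mismatch between the catalyst and the resident C1 centre may erode facial selectivity, and bromination of the ring alkene may compete.
- **Fallback (from 13 back to 14):** stereocontrol by the catalyst is replaced by separation and recycling. Ligand-free, still hydroxyl-directed bromochlorination (NBS, ClTi(OiPr)3) should give both anti adducts, 14 and its (1S,3S,4S) diastereomer F3. These are separable by chromatography because C1 is already fixed. F3 is returned to 13 by stereospecific anti reductive elimination with zinc dust in ethanol and resubmitted.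

3. Step 2.
- **What may go wrong:** addition to the very hindered, twisted enal may be sluggish and enantioselectivity may be eroded.
- **Fallback (from 2 and 4 back to 6):** direct Grignard addition should give the racemic carbinol F4. Dess–Martin oxidation under neutral conditions, which avoids conjugation of the alkene, should give the β,γ-unsaturated ketone F5. Corey–Bakshi–Shibata reduction with the (R)-oxazaborolidine and catecholborane in toluene at −78 °C follows. The bulky cyclohexenyl residue acts as the large group, and the 1,1-disubstituted alkene is not hydroborated, so the S carbinol 6 should result.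

Further compounds
F1 | step 10 | (1S,3Z)-5-(diethoxyphosphoryloxy)-3-methyl-1-(2,6,6-trimethylcyclohex-1-en-1-yl)pent-3-en-1-yl acetate | CC1=C([C@@H](OC(C)=O)C/C(C)=C\COP(=O)(OCC)OCC)C(C)(C)CCC1
F2 | step 10 | (1S,6R)-3,7,7-trimethyl-11-methylidenespiro[5.5]undec-3-en-1-yl acetate | C=C1CCCC(C)(C)[C@]12CC=C(C)C[C@@H]2OC(C)=O
F3 | step 8 | (1S,3S,4S)-4-bromo-3-chloro-5-hydroxy-3-methyl-1-(2,6,6-trimethylcyclohex-1-en-1-yl)pentyl acetate | CC1=C([C@@H](OC(C)=O)C[C@](C)(Cl)[C@@H](Br)CO)C(C)(C)CCC1
F4 | step 2 | racemic 3-methyl-1-(2,6,6-trimethylcyclohex-1-en-1-yl)but-3-en-1-ol | CC1=C(C(O)CC(C)=C)C(C)(C)CCC1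
F5 | step 2 | 3-methyl-1-(2,6,6-trimethylcyclohex-1-en-1-yl)but-3-en-1-one | CC1=C(C(=O)CC(C)=C)C(C)(C)CCC1
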